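The ring carbon C4, the carbinol carbon C3 and the side chain C1'–C11' form one thirteen-carbon string whose two oxygenated carbons, C3 and C10', lie one carbon in from either end; as a 1,2:12,13-diepoxide this string is C2-symmetric. It is therefore assembled in two directions: a heptane-1,7-diyl bis-Grignard reagent (C2'–C8') opens two molecules of (R)-epichlorohydrin at the epoxide CH2 with catalytic CuI, forming C1'–C2' and C8'–C9' and fixing both carbinol centres at once. The derived (R,R)-diepoxide is differentiated by hydride at one end and a 3,5-bis(benzyloxy)phenyl Grignard reagent at the other; carbonylative lactonization then closes ring B (the lactone) onto ring A (the arene).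

Key step: step 2

Assumption: isochromanone numbering is used (C1 carbonyl, O2, C3, C4; side chain C1'–C11'), and commercial (R)-epichlorohydrin of high enantiomeric purity is the only source of chirality.

Step 1
Reactants: 1 1,7-dibromoheptane
Product: 2 heptane-1,7-diylbis(magnesium bromide), used as a titrated THF solution
Conditions: Mg turnings (excess), I2 (cat.), THF, slow addition at 45 °C, high dilution
Reagents that add atoms: magnesium, [Mg]
Why: Grignard reagent formation by magnesium insertion into both primary C–Br bonds is reliable here because the seven-carbon tether does not cyclize readily and dilution limits Wurtz coupling; no stereocentre is involved.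

Step 2
Reactants: 2 heptane-1,7-diylbis(magnesium bromide); 3 (R)-epichlorohydrin (2.3 equiv)
Product: 4 (2R,12R)-1,13-dichlorotridecane-2,12-diol
Conditions: 2 added slowly to 3 and CuI (10 mol % per C–Mg), THF, −40 to −20 °C; sat. aq. NH4Cl
Reagents that add atoms: none
Why: Each C–Mg terminus transmetalates to a cuprate that attacks the unsubstituted epoxide carbon of 3 by SN2, opening the ring to a magnesium chloroalkoxide that is protonated on work-up. The closest known reaction type is the CuI-catalysed Grignard opening of epichlorohydrin to 1-chloroalkan-2-ols, run here at both ends of one chain. No ring is closed. The stereocentres C2 and C12 of 4 (later C3 and C10' of the target) come unchanged from the chiral pool, because no bond to the carbinol carbon is made or broken, and the descriptor stays R since CH2Cl outranks the new chain CH2. The selectivity needed is attack at the epoxide CH2 rather than at CH2Cl (direct chloride displacement would lead to the enantiomeric epoxide) or at a prematurely closed epoxide; it is secured by the soft cuprate, the strained unhindered epoxide terminus and the low temperature, which keeps the chloroalkoxide from closing. Because both termini are identical, only complete double reaction is required, which the excess of volatile 3 provides.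

Step 3
Reactants: 4 (2R,12R)-1,13-dichlorotridecane-2,12-diol
Product: 5 (2R,12R)-1,2:12,13-diepoxytridecane
Conditions: powdered NaOH (excess), Et2O, rt
Reagents that add atoms: none
Why: Double intramolecular Williamson etherification (3-exo-tet closure of each alkoxide onto the primary C–Cl carbon) forms both oxiranes without touching the C2–O and C12–O bonds, so the (R,R) configuration is retained.

Step 4
Reactants: 5 (2R,12R)-1,2:12,13-diepoxytridecane
Product: 6 (2S)-11-[(2R)-oxiran-2-yl]undecan-2-ol
Conditions: LiEt3BH (0.5 equiv, slow addition), THF, −78 to 0 °C; H2O; unreacted 5 recovered by chromatography and recycled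
Reagents that add atoms: none
Why: Super-Hydride reduction of a terminal epoxide delivers hydride by SN2 to the CH2 carbon only, so the C–O centre keeps its geometry (the descriptor becomes S because the former epoxide CH2 is now the lowest-ranked methyl carbon), and since the two epoxides of 5 are homotopic a deficit of hydride should give a single mono-opened product beside recoverable 5.

Step 5
Reactants: 6 (2S)-11-[(2R)-oxiran-2-yl]undecan-2-ol
Product: 7 (2R)-2-[(10S)-10-methoxyundecyl]oxirane
Conditions: MeI (3 equiv), then NaH (1.5 equiv), THF, 0 °C to rt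
Reagents that add atoms: iodomethane, CI
Why: Williamson ether synthesis, in which the sodium alkoxide is methylated on oxygen by SN2 at iodomethane, leaves the C–O stereocentre untouched, and the remote terminal epoxide tolerates the aprotic basic conditions.

Step 6
Reactants: 7 (2R)-2-[(10S)-10-methoxyundecyl]oxirane; 8 1-bromo-3,5-bis(benzyloxy)benzene (1.5 equiv)
Product: 10 (2R,12S)-1-[3,5-bis(benzyloxy)phenyl]-12-methoxytridecan-2-ol, via aryl Grignard reagent 9 (not isolated)
Conditions: 8, Mg, I2 (cat.), THF, reflux; then CuI (10 mol %), 7, THF, −30 to 0 °C; sat. aq. NH4Cl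
Reagents that add atoms: none
Why: Copper-catalysed Grignard opening of a terminal epoxide, in which the aryl cuprate attacks the CH2 carbon by SN2, retains the secondary C–O centre, which is R in the product because CH2Ar outranks the chain CH2; the methyl ether is inert.

Step 7
Reactants: 10 (2R,12S)-1-[3,5-bis(benzyloxy)phenyl]-12-methoxytridecan-2-ol
Product: 11 (2R,12S)-1-[3,5-bis(benzyloxy)-2-bromophenyl]-12-methoxytridecan-2-ol
Conditions: NBS (1.0 equiv), MeCN, 0 °C, dark
Reagents that add atoms: N-bromosuccinimide, O=C1CCC(=O)N1Br
Why: Electrophilic aromatic bromination of the electron-rich resorcinol diether with NBS should go to the position ortho to the alkyl chain and para to a benzyloxy group (the two such positions are equivalent), as is usual for 5-alkylresorcinol diethers, and the secondary alcohol is not oxidised under these conditions.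

Step 8
Reactants: 11 (2R,12S)-1-[3,5-bis(benzyloxy)-2-bromophenyl]-12-methoxytridecan-2-ol
Product: 12 (3R)-6,8-bis(benzyloxy)-3-[(10S)-10-methoxyundecyl]isochroman-1-one
Conditions: CO (balloon), Pd(PPh3)4 (10 mol %), K2CO3 (2 equiv), DMF, 100 °C
Reagents that add atoms: carbon monoxide, [C-]#[O+]
Why: Palladium-catalysed carbonylative lactonization (intramolecular alkoxycarbonylation of an aryl bromide) proceeds by oxidative addition of zerovalent palladium into the C–Br bond, CO insertion to the aroylpalladium species and capture by the C3 hydroxyl, closing the six-membered lactone ring B without touching either stereocentre.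

Step 9
Reactants: 12 (3R)-6,8-bis(benzyloxy)-3-[(10S)-10-methoxyundecyl]isochroman-1-one
Product: 13 (3R)-6,8-dihydroxy-3-[(10S)-10-methoxyundecyl]isochroman-1-one (CNP0242607.1)
Conditions: H2 (1 atm), 10% Pd/C, EtOAc–MeOH, rt
Reagents that add atoms: none
Why: Catalytic hydrogenolysis cleaves the two aryl benzyl ethers to the free phenols, while the lactone C3–O bond (homobenzylic, not benzylic), the alkyl methyl ether and both stereocentres are untouched.

Compound list
1 | 1,7-dibromoheptane | BrCCCCCCCBr | starting material
2 | heptane-1,7-diylbis(magnesium bromide) | Br[Mg]CCCCCCC[Mg]Br | intermediate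
3 | (R)-epichlorohydrin, (2R)-2-(chloromethyl)oxirane | ClC[C@H]1CO1 | starting material
4 | (2R,12R)-1,13-dichlorotridecane-2,12-diol | O[C@@H](CCl)CCCCCCCCC[C@@H](O)CCl | intermediate
5 | (2R,12R)-1,2:12,13-diepoxytridecane | O1C[C@H]1CCCCCCCCC[C@@H]1CO1 | intermediate
6 | (2S)-11-[(2R)-oxiran-2-yl]undecan-2-ol | C[C@H](O)CCCCCCCCC[C@@H]1CO1 | intermediate
7 | (2R)-2-[(10S)-10-methoxyundecyl]oxirane | CO[C@@H](C)CCCCCCCCC[C@@H]1CO1 | intermediate
8 | 1-bromo-3,5-bis(benzyloxy)benzene | Brc1cc(OCc2ccccc2)cc(OCc2ccccc2)c1 | starting material
9 | 3,5-bis(benzyloxy)phenylmagnesium bromide | Br[Mg]c1cc(OCc2ccccc2)cc(OCc2ccccc2)c1 | intermediate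
10 | (2R,12S)-1-[3,5-bis(benzyloxy)phenyl]-12-methoxytridecan-2-ol | CO[C@@H](C)CCCCCCCCC[C@@H](O)Cc1cc(OCc2ccccc2)cc(OCc2ccccc2)c1 | intermediate
11 | (2R,12S)-1-[3,5-bis(benzyloxy)-2-bromophenyl]-12-methoxytridecan-2-ol | CO[C@@H](C)CCCCCCCCC[C@@H](O)Cc1cc(OCc2ccccc2)cc(OCc2ccccc2)c1Br | intermediate
12 | (3R)-6,8-bis(benzyloxy)-3-[(10S)-10-methoxyundecyl]isochroman-1-one | CO[C@@H](C)CCCCCCCCC[C@@H]1Cc2cc(OCc3ccccc3)cc(OCc3ccccc3)c2C(=O)O1 | intermediate
13 | (3R)-6,8-dihydroxy-3-[(10S)-10-methoxyundecyl]isochroman-1-one | CO[C@@H](C)CCCCCCCCC[C@@H]1Cc2cc(O)cc(O)c2C(=O)O1 | target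

Total step count: 9.
Longest linear sequence: 9 steps (1 to 13); aryl bromide 8 is purchased and enters at step 6.

Steps most likely to fail

Step 4. Hydride may be delivered to both homotopic epoxides, or conversion may have to be held so low that recycling dominates. The fallback runs from 5 to 12 and breaks the symmetry with the aryl nucleophile instead. Grignard reagent 9 (from 8, as the limiting reagent) is added with catalytic CuI to a threefold excess of 5, with the surplus 5 recovered, to give (2R)-1-[3,5-bis(benzyloxy)phenyl]-11-[(2R)-oxiran-2-yl]undecan-2-ol F1. The remaining epoxide is reduced with excess LiEt3BH, where no stoichiometric control is needed, to (2R,12S)-1-[3,5-bis(benzyloxy)phenyl]tridecane-2,12-diol F2. NBS then gives (2R,12S)-1-[3,5-bis(benzyloxy)-2-bromophenyl]tridecane-2,12-diol F3. Carbonylative lactonization (CO, Pd(PPh3)4, K2CO3, DMF) consumes only the C2 hydroxyl, which closes the six-membered ring, and so tells the two alcohols apart, giving (3R)-6,8-bis(benzyloxy)-3-[(10S)-10-hydroxyundecyl]isochroman-1-one F4. Methylation of the remaining secondary alcohol under non-basic conditions (Me3OBF4, 1,8-bis(dimethylamino)naphthalene, CH2Cl2) gives 12.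

Step 2. The double addition may stall at one end. Magnesium bromide may open the epoxide with bromide. The chloroalkoxide may close early and be alkylated a second time. Wurtz coupling during formation of the bis-Grignard reagent may lower its titre. The fallback runs from 3 to 4 and keeps the two-directional plan with a different nucleophile. Hepta-1,6-diyne is deprotonated twice with n-BuLi (THF, −78 °C) to 1,7-dilithiohepta-1,6-diyne F5. With BF3·OEt2 at −78 °C this opens two molecules of 3 at the epoxide CH2 (alkynyllithium epoxide opening) to give, after aqueous NH4Cl, (2R,12R)-1,13-dichlorotrideca-4,9-diyne-2,12-diol F6. Hydrogenation of both alkynes (H2, PtO2, EtOAc) gives 4.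

Step 8. Oxidative addition into the electron-rich C–Br bond flanked by two ortho substituents may be slow under CO, so that protodebromination or catalyst decomposition competes. The fallback runs from 11 to 12 without palladium. n-BuLi (2.2 equiv, THF, −78 °C) deprotonates the hydroxyl and exchanges bromine for lithium to give lithium (2R,12S)-1-[3,5-bis(benzyloxy)-2-lithiophenyl]-12-methoxytridecan-2-olate F7. Quenching with CO2 and acidifying with aqueous HCl gives 2,4-bis(benzyloxy)-6-[(2R,12S)-2-hydroxy-12-methoxytridecyl]benzoic acid F8, which lactonizes on warming with catalytic TsOH in toluene to 12.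

Further compounds
F1 | step 4 | (2R)-1-[3,5-bis(benzyloxy)phenyl]-11-[(2R)-oxiran-2-yl]undecan-2-ol | O1C[C@H]1CCCCCCCCC[C@@H](O)Cc2cc(OCc3ccccc3)cc(OCc3ccccc3)c2
F2 | step 4 | (2R,12S)-1-[3,5-bis(benzyloxy)phenyl]tridecane-2,12-diol | C[C@H](O)CCCCCCCCC[C@@H](O)Cc1cc(OCc2ccccc2)cc(OCc2ccccc2)c1
F3 | step 4 | (2R,12S)-1-[3,5-bis(benzyloxy)-2-bromophenyl]tridecane-2,12-diol | C[C@H](O)CCCCCCCCC[C@@H](O)Cc1cc(OCc2ccccc2)cc(OCc2ccccc2)c1Br
F4 | step 4 | (3R)-6,8-bis(benzyloxy)-3-[(10S)-10-hydroxyundecyl]isochroman-1-one | C[C@H](O)CCCCCCCCC[C@@H]1Cc2cc(OCc3ccccc3)cc(OCc3ccccc3)c2C(=O)O1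
F5 | step 2 | 1,7-dilithiohepta-1,6-diyne | [Li]C#CCCCC#C[Li]
F6 | step 2 | (2R,12R)-1,13-dichlorotrideca-4,9-diyne-2,12-diol | O[C@@H](CCl)CC#CCCCC#CC[C@@H](O)CCl
F7 | step 8 | lithium (2R,12S)-1-[3,5-bis(benzyloxy)-2-lithiophenyl]-12-methoxytridecan-2-olate | CO[C@@H](C)CCCCCCCCC[C@@H](O[Li])Cc1cc(OCc2ccccc2)cc(OCc2ccccc2)c1[Li]
F8 | step 8 | 2,4-bis(benzyloxy)-6-[(2R,12S)-2-hydroxy-12-methoxytridecyl]benzoic acid | CO[C@@H](C)CCCCCCCCC[C@@H](O)Cc1cc(OCc2ccccc2)cc(OCc2ccccc2)c1C(=O)O
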